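**Retrosynthetic overview**

1. Ring A (the 3-methyltetronic acid) is opened last, by a Dieckmann disconnection to an (R)-2-propanoyloxy methyl ester. Its C5 stereocentre comes from methyl (R)-glycidate and is never part of a bond-forming event.
2. The side chain (C1'–C9', counted outward from C5 of ring A) is cut at C5'–C6'. C6' of the (6'E)-alkene carries two different carbon groups (CH3 and the C5' methylene), while C7' carries only H and C8'. C6' can therefore be the CCl2 carbon of a 1,1-dichloroalkene, whose two C–Cl bonds differ only in being trans or cis to C8'.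
3. Key step: a one-flask double Negishi coupling. The C5' alkylzinc replaces the trans chlorine (C5'–C6', fixing E) and Me2Zn then replaces the cis chlorine, so two C–C bonds and the alkene geometry arise from a precursor without geometry.
4. Zinc fragment: the (2'Z)-alkene comes from a Stork–Zhao iodo-olefination, followed by copper-catalysed opening of the glycidate. Dichloroalkene fragment: rings B (2,4-disubstituted furan) and C (3-furyl) are joined at the CH2 bridge, the chain is added by B-alkyl Suzuki coupling, then dichloro-olefination.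
5. Ring order: furans C and B are carried through from commercial furans; ring A is closed in the final step.

Key step: step 12

Remark: the target is treated as the 4-hydroxy enol tautomer of the tetronic acid, as drawn in its SMILES; C5 of ring A is R.

**Step 1**
Reactants: 1 3-bromofuran; 2 4-bromofuran-2-carbaldehyde
Product: 4 rac-(4-bromofuran-2-yl)(furan-3-yl)methanol, via furan-3-yllithium 3 (not isolated)
Conditions: n-BuLi, THF, –78 °C; then 2, –78 °C; H2O
Reagents that add atoms: none
Why: Bromine–lithium exchange gives furan-3-yllithium, which at –78 °C should add to the aldehyde (1,2-addition) much faster than it exchanges with the C4 bromide; the carbinol stereocentre is racemic and is removed in step 2.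

**Step 2**
Reactants: 4 rac-(4-bromofuran-2-yl)(furan-3-yl)methanol
Product: 5 4-bromo-2-(furan-3-ylmethyl)furan
Conditions: Et3SiH, CF3CO2H, CH2Cl2, –20 → 0 °C
Reagents that add atoms: none
Why: Ionic hydrogenation, in which the carbinol ionises to a cation stabilised by the furan-2-yl ring and is trapped by hydride from excess silane before it can alkylate another furan.

**Step 3**
Reactants: 5 4-bromo-2-(furan-3-ylmethyl)furan; 6 3,3-diethoxyprop-1-ene (acrolein diethyl acetal)
Product: 8 4-(3,3-diethoxypropyl)-2-(furan-3-ylmethyl)furan, via borane 7 (not isolated)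
Conditions: 6, 9-BBN, THF, 0 °C → rt; then 5, PdCl2(dppf) (5 mol %), 3 M aq. NaOH, THF, 65 °C
Reagents that add atoms: none
Why: Anti-Markovnikov hydroboration of the terminal alkene followed by B-alkyl Suzuki–Miyaura coupling at the C4 bromide of ring B, under aqueous base that leaves the acetal and both furans intact.

**Step 4**
Reactants: 8 4-(3,3-diethoxypropyl)-2-(furan-3-ylmethyl)furan
Product: 9 3-[5-(furan-3-ylmethyl)furan-3-yl]propanal
Conditions: pyridinium p-toluenesulfonate (cat.), acetone–H2O, 50 °C
Reagents that add atoms: water, O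
Why: Buffered acid-catalysed hydrolysis of the acyclic diethyl acetal, which should be mild enough to spare the acid-sensitive alkylfurans.

**Step 5**
Reactants: 9 3-[5-(furan-3-ylmethyl)furan-3-yl]propanal
Product: 10 4-(4,4-dichlorobut-3-en-1-yl)-2-(furan-3-ylmethyl)furan
Conditions: PPh3, BrCCl3, MeCN, 0 °C → rt
Reagents that add atoms: bromotrichloromethane, ClC(Cl)(Cl)Br
Why: Ramirez-type gem-dichloro-olefination, a Wittig reaction of Ph3P=CCl2 formed in situ, which proceeds at room temperature under non-acidic conditions.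

**Step 6**
Reactants: 11 ethyltriphenylphosphonium iodide; 12 3-{[tert-butyl(dimethyl)silyl]oxy}propanal
Product: 16 tert-butyl{[(3Z)-4-iodopent-3-en-1-yl]oxy}dimethylsilane, via ethylidene ylide 13 (not isolated), via iodoethylphosphonium iodide 14 (not isolated), via iodo ylide 15 (not isolated)
Conditions: 11, n-BuLi, THF, 0 °C → rt; I2, –78 °C; NaN(SiMe3)2, –20 °C; then 12, –78 °C → rt
Reagents that add atoms: iodine, II
Why: Stork–Zhao-type Wittig olefination with the α-iodo ylide, whose kinetically formed cis-oxaphosphetane should give the (Z)-2-iodoalkene with iodine cis to the chain.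

**Step 7**
Reactants: 16 tert-butyl{[(3Z)-4-iodopent-3-en-1-yl]oxy}dimethylsilane; 17 methyl (2R)-oxirane-2-carboxylate
Product: 20 methyl (2R,4Z)-7-{[tert-butyl(dimethyl)silyl]oxy}-2-hydroxy-4-methylhept-4-enoate, via alkenyllithium 18 (not isolated), via alkenylmagnesium bromide 19 (not isolated)
Conditions: t-BuLi (2 equiv), Et2O, –78 °C; MgBr2·OEt2, –78 → –40 °C; CuI (10 mol %), THF, then 17, –40 °C; H2O
Reagents that add atoms: none
Why: Iodine–lithium exchange and transmetalation retain the alkene geometry, and the copper-catalysed alkenyl Grignard should open the glycidate by SN2 attack at the unsubstituted C3 faster than it adds to the ester, so the (R) centre is carried over unchanged from the chiral pool and the alkene is Z.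

**Step 8**
Reactants: 20 methyl (2R,4Z)-7-{[tert-butyl(dimethyl)silyl]oxy}-2-hydroxy-4-methylhept-4-enoate
Product: 21 methyl (2R,4Z)-7-{[tert-butyl(dimethyl)silyl]oxy}-4-methyl-2-(propanoyloxy)hept-4-enoate
Conditions: (EtCO)2O, Et3N, DMAP (cat.), CH2Cl2, 0 °C → rt
Reagents that add atoms: propanoic anhydride, CCC(=O)OC(=O)CC
Why: DMAP-catalysed acylation of the secondary alcohol, which installs the three carbons of C2, C3 and the C3 methyl of ring A without touching the stereocentre.

**Step 9**
Reactants: 21 methyl (2R,4Z)-7-{[tert-butyl(dimethyl)silyl]oxy}-4-methyl-2-(propanoyloxy)hept-4-enoate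
Product: 22 methyl (2R,4Z)-7-hydroxy-4-methyl-2-(propanoyloxy)hept-4-enoate
Conditions: HF·pyridine, THF, 0 °C → rt
Reagents that add atoms: none
Why: Fluoride-mediated cleavage of the primary silyl ether under weakly acidic conditions that should neither hydrolyse the esters nor epimerise C2.

**Step 10**
Reactants: 22 methyl (2R,4Z)-7-hydroxy-4-methyl-2-(propanoyloxy)hept-4-enoate
Product: 23 methyl (2R,4Z)-7-iodo-4-methyl-2-(propanoyloxy)hept-4-enoate
Conditions: I2, PPh3, imidazole, CH2Cl2, 0 °C
Reagents that add atoms: iodine, II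
Why: Appel iodination of the primary alcohol by SN2 displacement of the alkoxyphosphonium ion, which is neutral toward the homoallylic alkene and the esters.

**Step 11**
Reactants: 23 methyl (2R,4Z)-7-iodo-4-methyl-2-(propanoyloxy)hept-4-enoate
Product: 24 [(3Z,6R)-7-methoxy-4-methyl-7-oxo-6-(propanoyloxy)hept-3-en-1-yl]zinc iodide (THF solution, used directly)
Conditions: Zn dust (activated with BrCH2CH2Br and Me3SiCl), LiCl, THF, 40 °C
Reagents that add atoms: zinc, [Zn]
Why: LiCl-assisted direct insertion of zinc into the primary C–I bond gives an alkylzinc iodide that tolerates both esters and is not basic enough to enolise C2.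

**Step 12**
Reactants: 24 [(3Z,6R)-7-methoxy-4-methyl-7-oxo-6-(propanoyloxy)hept-3-en-1-yl]zinc iodide; 10 4-(4,4-dichlorobut-3-en-1-yl)-2-(furan-3-ylmethyl)furan
Product: 26 methyl (2R,4Z,8E)-11-[5-(furan-3-ylmethyl)furan-3-yl]-4,8-dimethyl-2-(propanoyloxy)undeca-4,8-dienoate, via chloroalkene 25 (not isolated)
Conditions: 24 (1.3 equiv), 10, PdCl2(DPEphos) (5 mol %), THF–DMF, 23 °C; then Me2Zn, Pd(PtBu3)2 (5 mol %), 50 °C, same flask
Reagents that add atoms: dimethylzinc, C[Zn]C
Why: Zerovalent palladium, formed in situ from PdCl2(DPEphos), should insert into the C–Cl bond of 10 that is trans to the C8' methylene (the cis C–Cl is shielded by it); transmetalation with alkylzinc 24 and reductive elimination then form C5'–C6' (C7–C8 of 26) and leave the (8Z)-chloroalkene 25, after which Pd(PtBu3)2 inserts into the remaining hindered C–Cl bond and Me2Zn methylates it with retention. The closest known reaction type is the palladium-catalysed trans-selective monoalkylation of 1,1-dichloro-1-alkenes with alkylzinc reagents, followed by a second Negishi substitution of the resulting 2-chloro-2-alkene. No ring is closed and no stereocentre is created; the one new stereo-element, the C6'=C7' geometry, should be E because the first group to enter (C5') takes the trans site and the methyl group the cis site. The step needs mono- over dialkylation (the DPEphos catalyst should not activate the more electron-rich trisubstituted chloride 25 at 23 °C), trans over cis insertion (steric differentiation by C8'), retention in the second coupling (fast reductive elimination from the bulky PtBu3 complex) and chemoselectivity (organozincs leave both esters, the C2 stereocentre and the furans alone). In one flask two C–C bonds, the complete carbon skeleton and the trisubstituted E-alkene thus arise from a dichloroalkene that carries no stereochemical information.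

**Step 13**
Reactants: 26 methyl (2R,4Z,8E)-11-[5-(furan-3-ylmethyl)furan-3-yl]-4,8-dimethyl-2-(propanoyloxy)undeca-4,8-dienoate
Product: 27 (5R)-5-{(2Z,6E)-9-[5-(furan-3-ylmethyl)furan-3-yl]-2,6-dimethylnona-2,6-dien-1-yl}-4-hydroxy-3-methylfuran-2(5H)-one
Conditions: LiN(SiMe3)2 (2.5 equiv), THF, –78 → 0 °C; then 1 M HCl to pH 3, 0 °C
Reagents that add atoms: none
Why: Dieckmann cyclisation, in which the kinetically formed propanoate enolate attacks the neighbouring methyl ester (5-exo-trig acyl substitution) and the resulting tetronate anion resists further deprotonation, so the (R) centre set in step 7 should be retained.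

**Compound list**

1 | 3-bromofuran | Brc1ccoc1 | starting material
2 | 4-bromofuran-2-carbaldehyde | O=Cc1cc(Br)co1 | starting material
3 | furan-3-yllithium | [Li]c1ccoc1 | intermediate
4 | rac-(4-bromofuran-2-yl)(furan-3-yl)methanol | OC(c1cc(Br)co1)c1ccoc1 | intermediate
5 | 4-bromo-2-(furan-3-ylmethyl)furan | Brc1coc(Cc2ccoc2)c1 | intermediate
6 | 3,3-diethoxyprop-1-ene | C=CC(OCC)OCC | starting material
7 | 9-(3,3-diethoxypropyl)-9-borabicyclo[3.3.1]nonane | CCOC(CCB1C2CCCC1CCC2)OCC | intermediate
8 | 4-(3,3-diethoxypropyl)-2-(furan-3-ylmethyl)furan | CCOC(CCc1coc(Cc2ccoc2)c1)OCC | intermediate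
9 | 3-[5-(furan-3-ylmethyl)furan-3-yl]propanal | O=CCCc1coc(Cc2ccoc2)c1 | intermediate
10 | 4-(4,4-dichlorobut-3-en-1-yl)-2-(furan-3-ylmethyl)furan | ClC(Cl)=CCCc1coc(Cc2ccoc2)c1 | intermediate
11 | ethyltriphenylphosphonium iodide | CC[P+](c1ccccc1)(c1ccccc1)c1ccccc1.[I-] | starting material
12 | 3-{[tert-butyl(dimethyl)silyl]oxy}propanal | O=CCCO[Si](C)(C)C(C)(C)C | starting material
13 | ethylidenetriphenylphosphorane | CC=P(c1ccccc1)(c1ccccc1)c1ccccc1 | intermediate
14 | (1-iodoethyl)triphenylphosphonium iodide | CC(I)[P+](c1ccccc1)(c1ccccc1)c1ccccc1.[I-] | intermediate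
15 | (1-iodoethylidene)triphenylphosphorane | CC(I)=P(c1ccccc1)(c1ccccc1)c1ccccc1 | intermediate
16 | tert-butyl{[(3Z)-4-iodopent-3-en-1-yl]oxy}dimethylsilane | C/C(I)=C/CCO[Si](C)(C)C(C)(C)C | intermediate
17 | methyl (2R)-oxirane-2-carboxylate | COC(=O)[C@H]1CO1 | starting material
18 | [(2E)-5-{[tert-butyl(dimethyl)silyl]oxy}pent-2-en-2-yl]lithium (lithium cis to the chain) | C/C([Li])=C/CCO[Si](C)(C)C(C)(C)C | intermediate
19 | [(2Z)-5-{[tert-butyl(dimethyl)silyl]oxy}pent-2-en-2-yl]magnesium bromide (magnesium cis to the chain) | C/C([Mg]Br)=C/CCO[Si](C)(C)C(C)(C)C | intermediate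
20 | methyl (2R,4Z)-7-{[tert-butyl(dimethyl)silyl]oxy}-2-hydroxy-4-methylhept-4-enoate | COC(=O)[C@H](O)C/C(C)=C\CCO[Si](C)(C)C(C)(C)C | intermediate
21 | methyl (2R,4Z)-7-{[tert-butyl(dimethyl)silyl]oxy}-4-methyl-2-(propanoyloxy)hept-4-enoate | COC(=O)[C@H](OC(=O)CC)C/C(C)=C\CCO[Si](C)(C)C(C)(C)C | intermediate
22 | methyl (2R,4Z)-7-hydroxy-4-methyl-2-(propanoyloxy)hept-4-enoate | COC(=O)[C@H](OC(=O)CC)C/C(C)=C\CCO | intermediate
23 | methyl (2R,4Z)-7-iodo-4-methyl-2-(propanoyloxy)hept-4-enoate | COC(=O)[C@H](OC(=O)CC)C/C(C)=C\CCI | intermediate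
24 | [(3Z,6R)-7-methoxy-4-methyl-7-oxo-6-(propanoyloxy)hept-3-en-1-yl]zinc iodide | COC(=O)[C@H](OC(=O)CC)C/C(C)=C\CC[Zn]I | intermediate
25 | methyl (2R,4Z,8Z)-8-chloro-11-[5-(furan-3-ylmethyl)furan-3-yl]-4-methyl-2-(propanoyloxy)undeca-4,8-dienoate | COC(=O)[C@H](OC(=O)CC)C/C(C)=C\CC/C(Cl)=C/CCc1coc(Cc2ccoc2)c1 | intermediate
26 | methyl (2R,4Z,8E)-11-[5-(furan-3-ylmethyl)furan-3-yl]-4,8-dimethyl-2-(propanoyloxy)undeca-4,8-dienoate | COC(=O)[C@H](OC(=O)CC)C/C(C)=C\CC/C(C)=C/CCc1coc(Cc2ccoc2)c1 | intermediate
27 | (5R)-5-{(2Z,6E)-9-[5-(furan-3-ylmethyl)furan-3-yl]-2,6-dimethylnona-2,6-dien-1-yl}-4-hydroxy-3-methylfuran-2(5H)-one | CC1=C(O)[C@@H](C/C(C)=C\CC/C(C)=C/CCc2coc(Cc3ccoc3)c2)OC1=O | target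

**Step count**

Total step count: 13. Longest linear sequence: 8 steps (steps 6 to 13).

**Steps most likely to fail**

1. Step 12. The first substitution may lose mono-selectivity (a second alkylation by 24), insertion may occur at the cis C–Cl bond, or the alkene geometry may erode during the second oxidative addition. The fallback sets out from 10 and comes back at 26, replacing the geminal double substitution by a single stereoretentive coupling of a preformed alkenyl iodide. Treatment of 10 with n-BuLi (2.2 equiv, THF, –78 °C) should eliminate HCl to 4-(4-chlorobut-3-yn-1-yl)-2-(furan-3-ylmethyl)furan F1 and exchange its chlorine to give {4-[5-(furan-3-ylmethyl)furan-3-yl]but-1-yn-1-yl}lithium F2, which is quenched with MeI to 2-(furan-3-ylmethyl)-4-(pent-3-yn-1-yl)furan F3. Hydrozirconation with Cp2Zr(H)Cl (slight excess, THF, 40 °C, to equilibrate zirconium onto the methyl-bearing carbon) should give chlorobis(cyclopentadienyl){(2E)-5-[5-(furan-3-ylmethyl)furan-3-yl]pent-2-en-2-yl}zirconium F4, and iodinolysis (I2, 0 °C) then gives 2-(furan-3-ylmethyl)-4-[(3E)-4-iodopent-3-en-1-yl]furan F5. Negishi coupling of F5 with 24 (Pd(PPh3)4, THF, 40 °C) should deliver 26 with retention of the E geometry.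

2. Step 7. The alkenylmagnesium may add to the methyl ester of the glycidate (1,2-addition) or open the epoxide at its substituted carbon. The fallback sets out from 16 and comes back at 21, using an ester-free epoxide and adjusting the oxidation level afterwards. The same alkenylmagnesium bromide 19 with CuI opens (2R)-2-{[(4-methoxybenzyl)oxy]methyl}oxirane (COc1ccc(COC[C@H]2CO2)cc1) at its terminal carbon to give (2R,4Z)-7-{[tert-butyl(dimethyl)silyl]oxy}-1-[(4-methoxybenzyl)oxy]-4-methylhept-4-en-2-ol F6. Propanoylation ((EtCO)2O, DMAP) gives (2R,4Z)-7-{[tert-butyl(dimethyl)silyl]oxy}-1-[(4-methoxybenzyl)oxy]-4-methylhept-4-en-2-yl propanoate F7, and buffered DDQ removes the benzyl-type ether to give (2R,4Z)-7-{[tert-butyl(dimethyl)silyl]oxy}-1-hydroxy-4-methylhept-4-en-2-yl propanoate F8. This is oxidised at once (TEMPO, PhI(OAc)2) to (2R,4Z)-7-{[tert-butyl(dimethyl)silyl]oxy}-4-methyl-1-oxohept-4-en-2-yl propanoate F9 and then (NaClO2, Pinnick conditions) to (2R,4Z)-7-{[tert-butyl(dimethyl)silyl]oxy}-4-methyl-2-(propanoyloxy)hept-4-enoic acid F10. Esterification with Me3SiCHN2 in MeOH should give 21.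

3. Step 2. The cation may alkylate the electron-rich furans (oligomerisation), or a furan ring may open under acid, during the ionic hydrogenation. The fallback sets out from 4 and comes back at 5 by a wholly base-mediated deoxygenation. Oxidation of 4 with MnO2 (CH2Cl2, rt) should give (4-bromofuran-2-yl)(furan-3-yl)methanone F11, condensation with N2H4·H2O (EtOH, reflux) gives (4-bromofuran-2-yl)(furan-3-yl)methanone hydrazone F12, and KOtBu in DMSO at room temperature (low-temperature Wolff–Kishner variant) should expel nitrogen and give 5.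

**Further compounds**

F1 | step 12 | 4-(4-chlorobut-3-yn-1-yl)-2-(furan-3-ylmethyl)furan | ClC#CCCc1coc(Cc2ccoc2)c1
F2 | step 12 | {4-[5-(furan-3-ylmethyl)furan-3-yl]but-1-yn-1-yl}lithium | [Li]C#CCCc1coc(Cc2ccoc2)c1
F3 | step 12 | 2-(furan-3-ylmethyl)-4-(pent-3-yn-1-yl)furan | CC#CCCc1coc(Cc2ccoc2)c1
F4 | step 12 | chlorobis(cyclopentadienyl){(2E)-5-[5-(furan-3-ylmethyl)furan-3-yl]pent-2-en-2-yl}zirconium | C/C(=C\CCc1coc(Cc2ccoc2)c1)[Zr](Cl)(C1C=CC=C1)C1C=CC=C1
F5 | step 12 | 2-(furan-3-ylmethyl)-4-[(3E)-4-iodopent-3-en-1-yl]furan | C/C(I)=C\CCc1coc(Cc2ccoc2)c1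
F6 | step 7 | (2R,4Z)-7-{[tert-butyl(dimethyl)silyl]oxy}-1-[(4-methoxybenzyl)oxy]-4-methylhept-4-en-2-ol | COc1ccc(COC[C@H](O)C/C(C)=C\CCO[Si](C)(C)C(C)(C)C)cc1
F7 | step 7 | (2R,4Z)-7-{[tert-butyl(dimethyl)silyl]oxy}-1-[(4-methoxybenzyl)oxy]-4-methylhept-4-en-2-yl propanoate | COc1ccc(COC[C@H](OC(=O)CC)C/C(C)=C\CCO[Si](C)(C)C(C)(C)C)cc1
F8 | step 7 | (2R,4Z)-7-{[tert-butyl(dimethyl)silyl]oxy}-1-hydroxy-4-methylhept-4-en-2-yl propanoate | OC[C@H](OC(=O)CC)C/C(C)=C\CCO[Si](C)(C)C(C)(C)C
F9 | step 7 | (2R,4Z)-7-{[tert-butyl(dimethyl)silyl]oxy}-4-methyl-1-oxohept-4-en-2-yl propanoate | O=C[C@H](OC(=O)CC)C/C(C)=C\CCO[Si](C)(C)C(C)(C)C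
F10 | step 7 | (2R,4Z)-7-{[tert-butyl(dimethyl)silyl]oxy}-4-methyl-2-(propanoyloxy)hept-4-enoic acid | OC(=O)[C@H](OC(=O)CC)C/C(C)=C\CCO[Si](C)(C)C(C)(C)C
F11 | step 2 | (4-bromofuran-2-yl)(furan-3-yl)methanone | O=C(c1cc(Br)co1)c1ccoc1
F12 | step 2 | (4-bromofuran-2-yl)(furan-3-yl)methanone hydrazone | NN=C(c1cc(Br)co1)c1ccoc1
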